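The closed, stirred vessel held starting material, enzyme and added ligand at constant volume and temperature. Thursday's run had half the starting material of the new flask, with the same enzyme and added ligand.

- Thursday's: starting material 0.025 M; enzyme 50 µM; added ligand 0.18 mM; run made earlier
- flask: starting material 0.050 M; enzyme 50 µM; added ligand 0.18 mM; time 2.0 h

Thursday's run (percent of the starting material charged)

| time / min | product / % |
|---|---|
| 2.00 | 4 |
| 3.00 | 6 |
| 5.00 | 4 |
| 8.00 | 9 |
| 15.0 | 14 |
| 25.0 | 23 |

(standard deviation of a reading: 1.5 percentage points)

- the best time, 2.0 h at the latest, for product
- the amount of product, in percent of the starting material charged, at that time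

- a reading or a percentage of product counts all its forms, free or not

I turned each of Thursday's rows into the turnover w, the product formed per minute per enzyme charged, counted from the start. The last row gave w = 4.60 min⁻¹. Going up the table, the row at 15.0 min gave 4.67 min⁻¹ and the row at 8.00 min gave 5.62 min⁻¹, so these three lay close. The rows at 2.00 min and 5.00 min gave 10.0 min⁻¹ and 4.00 min⁻¹, but each rests on a reading of 4% with a scatter of 1.5 percentage points, so I gave them little weight.

A steady w was the zero of my scale. That is the zero-order case, where the rate at a fixed enzyme charge does not change with the starting material. Thursday's product rose overall up to its last reading at 25.0 min, so I chose 2.0 h for the new flask, and w, carried over unchanged, then gave 55.2%.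

The forecast, higher than my line, gave 60% at 2 h, holding that “the yield should keep rising”.

The new flask gave 49.8% at 2.00 h, which is 5.4 points less than my line.

    starting material + enzyme → product + enzyme, rate k1*[starting material]^2*[enzyme]/(1 + ([starting material]/Kh1)^2) (13.5 mM, k = 3.84 × 10⁶ L² mol⁻² h⁻¹)
    enzyme + product ⇌ idle complex A (K = 36.0 L mol⁻¹, k = 11.9 L mol⁻¹ h⁻¹)
    enzyme + added ligand ⇌ idle complex B (K = 9900 L mol⁻¹, k = 42600 L mol⁻¹ h⁻¹)

At 1.00 h this flask held 28.2% product, close to the 27.6% that w gives. With 8.5 × 10⁻⁵ M of enzyme and the other charges unchanged, w gives 93.8% at 2.00 h, and that neighbouring flask reached 76.2%.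

The numbers in the tables stem from a simulated flask for substances that don't exist; noise was put on by code.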